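**Retrosynthetic overview**

1. The strategy rests on ring C: C3 carries the methoxy group and lies between the C4 ketone and C2, and C2 bears O1 and the 4-methoxyphenyl ring (ring B). C2=C3 is therefore cut to an alpha-methoxy keto-ylide carbon (C3) on C4 and the carbonyl (C2) of a 4-methoxybenzoate on the C8a oxygen, joined by an intramolecular ester Wittig olefination.
2. The keto-ylide comes from the C4a aroyl chloride and Ph3P=CHOMe. The acid comes from Pinnick oxidation of an O-anisoylated salicylaldehyde, made by ortho-formylation of a 2,3,5-trisubstituted phenol at its only free ortho carbon.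
3. The side-chain stereocentre on C8 is cut back to a 1,1-diarylethene (hydroxyl-directed asymmetric hydrogenation), built from 4-benzyloxyphenylmagnesium bromide and dibenzylated 2,4,6-trihydroxyacetophenone.
4. Ring order: ring A, ring B and the side-chain arene are bought; ring C is the only ring formed (step 8); the three benzyl ethers are removed last.

Key step: step 8

Remark: the stereocentre in the SMILES is (R) (ring A carbon > 4-hydroxyphenyl > CH3 > H) and keeps this descriptor in every intermediate; the sense of induction in step 3 cannot be predicted safely for this doubly ortho-substituted styrene, so the ligand antipode that gives (R)-7 is assumed to be fixed in a first run and the configuration confirmed (for example by X-ray analysis of the 4-bromobenzoate of 7) before material is carried on.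

**Route**

Step 1
Reactants: 1 2,4,6-trihydroxyacetophenone
Product: 2 1-[2,4-bis(benzyloxy)-6-hydroxyphenyl]ethan-1-one
Conditions: BnBr (2.05 equiv), K2CO3 (2.2 equiv), DMF, rt
Reagents that add atoms: benzyl bromide, BrCc1ccccc1
Why: Williamson etherification, in which the 4-OH and one ortho OH are alkylated while the remaining ortho OH, hydrogen-bonded to the acetyl carbonyl, is the least nucleophilic and should stay free.

Step 2
Reactants: 2 1-[2,4-bis(benzyloxy)-6-hydroxyphenyl]ethan-1-one; 3 1-(benzyloxy)-4-bromobenzene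
Product: 6 3,5-bis(benzyloxy)-2-[1-(4-benzyloxyphenyl)ethenyl]phenol, via arylmagnesium bromide 4 (not isolated), via tertiary carbinol 5 (not isolated)
Conditions: 3, Mg, THF (gives 4, 3.5 equiv); 2, LaCl3·2LiCl (1 equiv), THF, 0 °C to rt; aq NH4Cl; PPTS (cat.), toluene, 50 °C
Reagents that add atoms: none
Why: Grignard addition to the aryl methyl ketone (one equivalent of 4 is spent on the phenol, and LaCl3·2LiCl favours 1,2-addition over enolisation), then acid-catalysed E1 dehydration of carbinol 5, whose cation is stabilised by both electron-rich arenes.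

Step 3
Reactants: 6 3,5-bis(benzyloxy)-2-[1-(4-benzyloxyphenyl)ethenyl]phenol
Product: 7 3,5-bis(benzyloxy)-2-[(1R)-1-(4-benzyloxyphenyl)ethyl]phenol
Conditions: H2 (20 bar), Rh(nbd)2BF4 (2 mol %), the appropriate enantiomer of the Josiphos ligand 1-[2-(diphenylphosphino)ferrocenyl]ethyldi-tert-butylphosphine (2.2 mol %, see remark), CH2Cl2/MeOH, 30 °C
Reagents that add atoms: none
Why: Hydroxyl-directed rhodium-catalysed asymmetric hydrogenation of a 2-(1-arylvinyl)phenol, in which the free ortho OH and the alkene chelate the cationic rhodium–diphosphine so that H2 is delivered to one enantioface fixed by the ligand antipode (chosen to give R), while benzyl ethers are inert to the homogeneous catalyst.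

Step 4
Reactants: 7 3,5-bis(benzyloxy)-2-[(1R)-1-(4-benzyloxyphenyl)ethyl]phenol
Product: 9 4,6-bis(benzyloxy)-3-[(1R)-1-(4-benzyloxyphenyl)ethyl]-2-hydroxybenzaldehyde, via hydroxymethylphenol 8 (not isolated)
Conditions: MgCl2 (2 equiv), Et3N (4 equiv), (CH2O)n (6 equiv), THF, reflux; cold 1 M HCl work-up
Reagents that add atoms: paraformaldehyde (formaldehyde source), C=O
Why: Magnesium-mediated ortho-formylation (Casnati–Skattebøl), in which the magnesium phenoxide delivers formaldehyde only to an ortho carbon, of which just one is free, and hydroxymethyl intermediate 8 is oxidised by a second formaldehyde through hydride transfer, so the CH between the two benzyloxy groups is not reached.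

Step 5
Reactants: 9 4,6-bis(benzyloxy)-3-[(1R)-1-(4-benzyloxyphenyl)ethyl]-2-hydroxybenzaldehyde; 10 4-methoxybenzoyl chloride
Product: 11 3,5-bis(benzyloxy)-6-[(1R)-1-(4-benzyloxyphenyl)ethyl]-2-formylphenyl 4-methoxybenzoate
Conditions: Et3N (2 equiv), DMAP (0.2 equiv), CH2Cl2, 0 °C to rt
Reagents that add atoms: none
Why: DMAP-catalysed O-acylation of the only free hydroxyl group, which places the future C2 carbonyl and ring B on the oxygen that becomes O1 and leaves the aldehyde untouched.

Step 6
Reactants: 11 3,5-bis(benzyloxy)-6-[(1R)-1-(4-benzyloxyphenyl)ethyl]-2-formylphenyl 4-methoxybenzoate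
Product: 12 4,6-bis(benzyloxy)-3-[(1R)-1-(4-benzyloxyphenyl)ethyl]-2-[(4-methoxybenzoyl)oxy]benzoic acid
Conditions: NaClO2 (3 equiv), NaH2PO4 (3 equiv), 2-methyl-2-butene (20 equiv), t-BuOH/THF/H2O, 0 °C to rt
Reagents that add atoms: sodium chlorite, [Na+].[O-]Cl=O
Why: Pinnick oxidation at about pH 4 converts the aldehyde into the acid without touching the aryl ester, the benzyl ethers or the benzylic centre, and 2-methyl-2-butene removes HOCl before it can chlorinate the electron-rich rings.

Step 7
Reactants: 12 4,6-bis(benzyloxy)-3-[(1R)-1-(4-benzyloxyphenyl)ethyl]-2-[(4-methoxybenzoyl)oxy]benzoic acid; 13 (methoxymethyl)triphenylphosphonium chloride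
Product: 17 3,5-bis(benzyloxy)-6-[(1R)-1-(4-benzyloxyphenyl)ethyl]-2-[2-methoxy-2-(triphenyl-λ5-phosphanylidene)acetyl]phenyl 4-methoxybenzoate, via methoxymethylidenetriphenylphosphorane 14 (not isolated), via aroyl chloride 15 (not isolated), via acylphosphonium chloride 16 (not isolated)
Conditions: 12, Me2C=C(Cl)NMe2 (1.1 equiv), CH2Cl2, 0 °C to rt, evaporate (gives 15); 13 (2.2 equiv), NaN(SiMe3)2 (2.1 equiv), THF, 0 °C (gives 14); 15 in THF added at −78 °C, then to −20 °C
Reagents that add atoms: none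
Why: Neutral acid chloride formation with an alpha-chloroenamine, then C-acylation of the unstabilised ylide 14 and transylidation (a second equivalent of 14 deprotonates salt 16); at −78 °C the acid chloride should react far faster than the aryl ester, as in the known acylation of alkylidenephosphoranes by O-acylsalicyloyl chlorides.

Step 8
Reactants: 17 3,5-bis(benzyloxy)-6-[(1R)-1-(4-benzyloxyphenyl)ethyl]-2-[2-methoxy-2-(triphenyl-λ5-phosphanylidene)acetyl]phenyl 4-methoxybenzoate
Product: 19 5,7-bis(benzyloxy)-8-[(1R)-1-(4-benzyloxyphenyl)ethyl]-3-methoxy-2-(4-methoxyphenyl)-4H-chromen-4-one, via oxaphosphetane 18 (not isolated)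
Conditions: toluene (0.02 M), 110 °C, Ar
Reagents that add atoms: none
Why: Proposed new method: the ylide carbon (future C3) adds across the carbonyl of the neighbouring 4-methoxybenzoate (future C2) to give the fused 1,2-oxaphosphetane 18, which undergoes cycloreversion with loss of triphenylphosphine oxide to the C2=C3 bond, the 3-methoxy group being carried in by the ylide. The closest known reaction is the intramolecular ester Wittig olefination of 2-acyloxyphenacylidene-triphenylphosphoranes to chromones and flavones; new here is the alpha-methoxy substituent on the keto-stabilised ylide carbon, which has not been shown to olefinate an ester. Ring C closes by a 6-exo-trig attack of C3 on the ester carbonyl, made feasible by the ortho relationship of the two groups on ring A and by the activated aryl ester. No stereocentre is formed, and the benzylic centre on C8 sees only neutral thermal conditions. The step needs olefination to win over O-to-C acyl transfer; because the ylide carbon has no hydrogen, a C-acylated phosphonium phenoxide cannot be drained off by proton transfer to a diacyl ylide and can only revert or go on to 18, and the non-polar solvent disfavours the charge-separated phenoxide. The regiochemistry is fixed because only the C8a oxygen carries the acyl group.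

Step 9
Reactants: 19 5,7-bis(benzyloxy)-8-[(1R)-1-(4-benzyloxyphenyl)ethyl]-3-methoxy-2-(4-methoxyphenyl)-4H-chromen-4-one
Product: 20 5,7-dihydroxy-8-[(1R)-1-(4-hydroxyphenyl)ethyl]-3-methoxy-2-(4-methoxyphenyl)-4H-chromen-4-one
Conditions: H2 (1 atm), 10% Pd/C, EtOAc/MeOH, rt
Reagents that add atoms: none
Why: Catalytic hydrogenolysis of the three benzyl aryl ethers; the tetrasubstituted conjugated C2=C3 bond, the two methyl ethers and the C–C bonds at the benzylic stereocentre should not be cleaved at 1 atm and room temperature.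

**Compound list**

1 | 2,4,6-trihydroxyacetophenone | CC(=O)c1c(O)cc(O)cc1O | starting material
2 | 1-[2,4-bis(benzyloxy)-6-hydroxyphenyl]ethan-1-one | CC(=O)c1c(O)cc(OCc2ccccc2)cc1OCc1ccccc1 | intermediate
3 | 1-(benzyloxy)-4-bromobenzene | Brc1ccc(OCc2ccccc2)cc1 | starting material
4 | [4-(benzyloxy)phenyl]magnesium bromide | Br[Mg]c1ccc(OCc2ccccc2)cc1 | intermediate
5 | 3,5-bis(benzyloxy)-2-[1-(4-benzyloxyphenyl)-1-hydroxyethyl]phenol (racemic) | CC(O)(c1ccc(OCc2ccccc2)cc1)c1c(O)cc(OCc2ccccc2)cc1OCc1ccccc1 | intermediate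
6 | 3,5-bis(benzyloxy)-2-[1-(4-benzyloxyphenyl)ethenyl]phenol | C=C(c1ccc(OCc2ccccc2)cc1)c1c(O)cc(OCc2ccccc2)cc1OCc1ccccc1 | intermediate
7 | 3,5-bis(benzyloxy)-2-[(1R)-1-(4-benzyloxyphenyl)ethyl]phenol | Oc1cc(OCc2ccccc2)cc(OCc2ccccc2)c1[C@H](C)c1ccc(OCc2ccccc2)cc1 | intermediate
8 | 3,5-bis(benzyloxy)-2-[(1R)-1-(4-benzyloxyphenyl)ethyl]-6-(hydroxymethyl)phenol (present as its magnesium salt) | OCc1c(OCc2ccccc2)cc(OCc2ccccc2)c([C@H](C)c2ccc(OCc3ccccc3)cc2)c1O | intermediate
9 | 4,6-bis(benzyloxy)-3-[(1R)-1-(4-benzyloxyphenyl)ethyl]-2-hydroxybenzaldehyde | O=Cc1c(OCc2ccccc2)cc(OCc2ccccc2)c([C@H](C)c2ccc(OCc3ccccc3)cc2)c1O | intermediate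
10 | 4-methoxybenzoyl chloride | COc1ccc(C(Cl)=O)cc1 | starting material
11 | 3,5-bis(benzyloxy)-6-[(1R)-1-(4-benzyloxyphenyl)ethyl]-2-formylphenyl 4-methoxybenzoate | O=Cc1c(OCc2ccccc2)cc(OCc2ccccc2)c([C@H](C)c2ccc(OCc3ccccc3)cc2)c1OC(=O)c1ccc(OC)cc1 | intermediate
12 | 4,6-bis(benzyloxy)-3-[(1R)-1-(4-benzyloxyphenyl)ethyl]-2-[(4-methoxybenzoyl)oxy]benzoic acid | OC(=O)c1c(OCc2ccccc2)cc(OCc2ccccc2)c([C@H](C)c2ccc(OCc3ccccc3)cc2)c1OC(=O)c1ccc(OC)cc1 | intermediate
13 | (methoxymethyl)triphenylphosphonium chloride | COC[P+](c1ccccc1)(c1ccccc1)c1ccccc1.[Cl-] | starting material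
14 | (methoxymethylidene)triphenyl-λ5-phosphane | COC=P(c1ccccc1)(c1ccccc1)c1ccccc1 | intermediate
15 | 4,6-bis(benzyloxy)-3-[(1R)-1-(4-benzyloxyphenyl)ethyl]-2-[(4-methoxybenzoyl)oxy]benzoyl chloride | ClC(=O)c1c(OCc2ccccc2)cc(OCc2ccccc2)c([C@H](C)c2ccc(OCc3ccccc3)cc2)c1OC(=O)c1ccc(OC)cc1 | intermediate
16 | {2-[4,6-bis(benzyloxy)-3-[(1R)-1-(4-benzyloxyphenyl)ethyl]-2-(4-methoxybenzoyloxy)phenyl]-1-methoxy-2-oxoethyl}triphenylphosphonium chloride (CH(OMe) centre unassigned) | COC(C(=O)c1c(OCc2ccccc2)cc(OCc2ccccc2)c([C@H](C)c2ccc(OCc3ccccc3)cc2)c1OC(=O)c1ccc(OC)cc1)[P+](c1ccccc1)(c1ccccc1)c1ccccc1.[Cl-] | intermediate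
17 | 3,5-bis(benzyloxy)-6-[(1R)-1-(4-benzyloxyphenyl)ethyl]-2-[2-methoxy-2-(triphenyl-λ5-phosphanylidene)acetyl]phenyl 4-methoxybenzoate | COC(C(=O)c1c(OCc2ccccc2)cc(OCc2ccccc2)c([C@H](C)c2ccc(OCc3ccccc3)cc2)c1OC(=O)c1ccc(OC)cc1)=P(c1ccccc1)(c1ccccc1)c1ccccc1 | intermediate
18 | 1,2-oxaphosphetane fused across C2–C3 of the chroman-4-one (C2 bears O1, the 4-methoxyphenyl group and the O–P oxygen; C3 bears OMe and PPh3; ring-fusion centres unassigned) | COc1ccc(cc1)C12Oc3c([C@H](C)c4ccc(OCc5ccccc5)cc4)c(OCc4ccccc4)cc(OCc4ccccc4)c3C(=O)C1(OC)P(c1ccccc1)(c1ccccc1)(c1ccccc1)O2 | intermediate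
19 | 5,7-bis(benzyloxy)-8-[(1R)-1-(4-benzyloxyphenyl)ethyl]-3-methoxy-2-(4-methoxyphenyl)-4H-chromen-4-one | COc1ccc(-c2oc3c([C@H](C)c4ccc(OCc5ccccc5)cc4)c(OCc4ccccc4)cc(OCc4ccccc4)c3c(=O)c2OC)cc1 | intermediate
20 | 5,7-dihydroxy-8-[(1R)-1-(4-hydroxyphenyl)ethyl]-3-methoxy-2-(4-methoxyphenyl)-4H-chromen-4-one | COc1ccc(-c2oc3c([C@H](C)c4ccc(O)cc4)c(O)cc(O)c3c(=O)c2OC)cc1 | target

**Step count and risks**

Total steps: 9. Longest linear sequence: 9 steps (1 to 20).

Steps most likely to fail:

1. Step 8 (key step). The fully substituted, more hindered ylide carbon may add to the ester too slowly below the temperature at which the ylide decomposes, or aryloxide expulsion (acyl migration) may outrun P–O ring closure. The fallback uses known chemistry: the same ring closure is run with the unsubstituted ylide and oxygen is placed on C3 afterwards. It sets out from acid 12. Conversion into acid chloride 15 as in step 7 and acylation of methylidenetriphenylphosphorane (2 equiv, from methyltriphenylphosphonium bromide and NaN(SiMe3)2, THF, −78 °C) should give the parent keto-ylide F1. Heating in toluene closes ring C by the precedented ester Wittig reaction to the 3-unsubstituted flavone F2. Dimethyldioxirane in acetone/CH2Cl2 at 0 °C epoxidises C2=C3 to the 2,3-epoxide F3, which a trace of p-TsOH isomerises to the flavonol F4. MeI and K2CO3 in acetone methylate the 3-OH, and the route is rejoined at 19.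

2. Step 7. The basic, unstabilised ylide 14 may attack the 4-methoxybenzoate (acyl scrambling and loss of the ester) in competition with the doubly ortho-substituted acid chloride. In the fallback the ester is put on last, onto a phenolic keto-ylide. It sets out from salicylaldehyde 9. Allyl bromide and K2CO3 in DMF give the allyl ether F5, and Pinnick oxidation as in step 6 gives the acid F6. 1-Chloro-N,N,2-trimethylprop-1-en-1-amine gives the acid chloride F7, which acylates 14 (2 equiv, THF, −78 °C, no ester present) to the allyloxy keto-ylide F8. Pd(PPh3)4 (cat.) and morpholine in THF at rt remove the allyl group to give the hydroxy keto-ylide F9. 4-Methoxybenzoyl chloride 10 and pyridine in CH2Cl2 at 0 °C then acylate the phenol (the ylide carbon bears no hydrogen and cannot be acylated irreversibly), and the route is rejoined at 17.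

3. Step 3. Facial selectivity may be poor because ring A carries two ortho substituents and the directing OH competes with the flanking benzyloxy group for a place near the metal; turnover may also be slow. The fallback changes the mode of activation from metal chelation to Brønsted-acid organocatalysis. It sets out from 6: a chiral phosphoric acid (3,3'-bis(2,4,6-triisopropylphenyl)-1,1'-binaphthyl-2,2'-diyl hydrogen phosphate, 5 mol %, antipode chosen as in the remark) and Hantzsch ester (diethyl 2,6-dimethyl-1,4-dihydropyridine-3,5-dicarboxylate) in CH2Cl2 at rt protonate the alkene to an ortho-quinone methide paired with the chiral phosphate, and hydride transfer to one face should give 7 directly, where the route is rejoined. This known transfer hydrogenation of 2-(1-arylvinyl)phenols makes no compound outside the list (F0).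

**Further compounds**

F1 | step 8 | 3,5-bis(benzyloxy)-6-[(1R)-1-(4-benzyloxyphenyl)ethyl]-2-[(triphenyl-λ5-phosphanylidene)acetyl]phenyl 4-methoxybenzoate | O=C(C=P(c1ccccc1)(c1ccccc1)c1ccccc1)c1c(OCc2ccccc2)cc(OCc2ccccc2)c([C@H](C)c2ccc(OCc3ccccc3)cc2)c1OC(=O)c1ccc(OC)cc1
F2 | step 8 | 5,7-bis(benzyloxy)-8-[(1R)-1-(4-benzyloxyphenyl)ethyl]-2-(4-methoxyphenyl)-4H-chromen-4-one | COc1ccc(-c2cc(=O)c3c(OCc4ccccc4)cc(OCc4ccccc4)c([C@H](C)c4ccc(OCc5ccccc5)cc4)c3o2)cc1
F3 | step 8 | 2,3-epoxide of F2 (2,3-epoxy-5,7-bis(benzyloxy)-8-[(1R)-1-(4-benzyloxyphenyl)ethyl]-2-(4-methoxyphenyl)chroman-4-one, epoxide centres unassigned) | COc1ccc(cc1)C12OC1C(=O)c1c(OCc3ccccc3)cc(OCc3ccccc3)c([C@H](C)c3ccc(OCc4ccccc4)cc3)c1O2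
F4 | step 8 | 5,7-bis(benzyloxy)-8-[(1R)-1-(4-benzyloxyphenyl)ethyl]-3-hydroxy-2-(4-methoxyphenyl)-4H-chromen-4-one | COc1ccc(-c2oc3c([C@H](C)c4ccc(OCc5ccccc5)cc4)c(OCc4ccccc4)cc(OCc4ccccc4)c3c(=O)c2O)cc1
F5 | step 7 | 2-(allyloxy)-4,6-bis(benzyloxy)-3-[(1R)-1-(4-benzyloxyphenyl)ethyl]benzaldehyde | O=Cc1c(OCc2ccccc2)cc(OCc2ccccc2)c([C@H](C)c2ccc(OCc3ccccc3)cc2)c1OCC=C
F6 | step 7 | 2-(allyloxy)-4,6-bis(benzyloxy)-3-[(1R)-1-(4-benzyloxyphenyl)ethyl]benzoic acid | OC(=O)c1c(OCc2ccccc2)cc(OCc2ccccc2)c([C@H](C)c2ccc(OCc3ccccc3)cc2)c1OCC=C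
F7 | step 7 | 2-(allyloxy)-4,6-bis(benzyloxy)-3-[(1R)-1-(4-benzyloxyphenyl)ethyl]benzoyl chloride | ClC(=O)c1c(OCc2ccccc2)cc(OCc2ccccc2)c([C@H](C)c2ccc(OCc3ccccc3)cc2)c1OCC=C
F8 | step 7 | 1-{2-(allyloxy)-4,6-bis(benzyloxy)-3-[(1R)-1-(4-benzyloxyphenyl)ethyl]phenyl}-2-methoxy-2-(triphenyl-λ5-phosphanylidene)ethan-1-one | COC(C(=O)c1c(OCc2ccccc2)cc(OCc2ccccc2)c([C@H](C)c2ccc(OCc3ccccc3)cc2)c1OCC=C)=P(c1ccccc1)(c1ccccc1)c1ccccc1
F9 | step 7 | 1-{4,6-bis(benzyloxy)-3-[(1R)-1-(4-benzyloxyphenyl)ethyl]-2-hydroxyphenyl}-2-methoxy-2-(triphenyl-λ5-phosphanylidene)ethan-1-one | COC(C(=O)c1c(OCc2ccccc2)cc(OCc2ccccc2)c([C@H](C)c2ccc(OCc3ccccc3)cc2)c1O)=P(c1ccccc1)(c1ccccc1)c1ccccc1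
F0 | step 3 | none | none
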